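**Retrosynthetic overview**

1. Germacrane numbering: ring A = 3(2H)-furanone (O, C1–C4; C3 ketone, C15 methyl on C4); ring B = butenolide (O, C6, C7, C11, C12; C13 = CH2OAc on C11); ring C = ten-membered carbocycle C1–C10 (C8 senecioate, C14 methyl on C10). Target = 4S, 8S, 10S, 5E.
2. Last step: seco acid 20 + CO give rings C and B in one palladium-mediated operation (bonds C6–C7, C11–C12 and O–C12; C12 comes from CO), with acetate and senecioate already in place.
3. Ring A is made before that by acyl–alkyne coupling of alkyne 8 with acid chloride 16 and amine-assisted ring closure (bonds C2–C3 and O–C1).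
4. Alkyne 8 comes from crotonaldehyde and a silylacetylene (sets C10), propargyl acetate (sets C8) and senecioic acid; acid chloride 16 comes from (R)-lactic acid, pivalaldehyde and tert-butyl bromoacetate (sets C4).
5. Order of ring formation: ring A first, then rings C and B together.

**Assumptions**

- For steps 1 and 2 (and the transfer hydrogenation in the fallback to step 2) the ligand enantiomer written is assumed to give the drawn configuration; if the first batch shows the opposite sense, the mirror-image ligand is used.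
- (R)-Lactic acid (D-lactic acid) is taken as a commercial starting material.

**Route**

Step 1
Reactants: 1 (E)-but-2-enal; 2 ethynyltri(propan-2-yl)silane
Product: 3 (3S)-3-methyl-5-[tri(propan-2-yl)silyl]pent-4-ynal
Conditions: [Rh(OAc)(C2H4)2]2 (2.5 mol%), (R)-DTBM-SEGPHOS (6 mol%), MeOH, 40 °C
Reagents that add atoms: none
Why: Rhodium-catalysed asymmetric conjugate alkynylation of an enal, in which the alkynylrhodium–bisphosphine species adds to one enantioface of the enal and the bulky silyl group suppresses alkyne dimerisation, so that the ligand sets C10 as S.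

Step 2
Reactants: 3 (3S)-3-methyl-5-[tri(propan-2-yl)silyl]pent-4-ynal; 4 prop-2-yn-1-yl acetate
Product: 5 (4S,6S)-4-hydroxy-6-methyl-8-[tri(propan-2-yl)silyl]octa-2,7-diyn-1-yl acetate
Conditions: Me2Zn (3 equiv), (R,R)-ProPhenol (20 mol%), Ph3PO (40 mol%), toluene, 0 °C; aq. NH4Cl
Reagents that add atoms: none
Why: Zinc–ProPhenol catalysed asymmetric alkynylation of an aldehyde, in which only the terminal alkyne of 4 can be zincated (the alkyne of 3 is silyl-capped) and the dinuclear zinc catalyst delivers it to one aldehyde face, so that C8 is set as S under catalyst control.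

Step 3
Reactants: 5 (4S,6S)-4-hydroxy-6-methyl-8-[tri(propan-2-yl)silyl]octa-2,7-diyn-1-yl acetate; 6 3-methylbut-2-enoic acid
Product: 7 (4S,6S)-1-acetoxy-6-methyl-8-[tri(propan-2-yl)silyl]octa-2,7-diyn-4-yl 3-methylbut-2-enoate
Conditions: iPrN=C=NiPr (1.3 equiv), 4-(dimethylamino)pyridine (10 mol%), CH2Cl2, 0 °C to rt
Reagents that add atoms: none
Why: Steglich esterification acylates the propargylic alcohol on oxygen, so C8 keeps its configuration, and the low amine loading avoids deconjugation of the senecioyl group.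

Step 4
Reactants: 7 (4S,6S)-1-acetoxy-6-methyl-8-[tri(propan-2-yl)silyl]octa-2,7-diyn-4-yl 3-methylbut-2-enoate
Product: 8 (4S,6S)-1-acetoxy-6-methylocta-2,7-diyn-4-yl 3-methylbut-2-enoate
Conditions: Bu4NF (1.2 equiv), AcOH (1.2 equiv), THF, 0 °C
Reagents that add atoms: none
Why: Fluoride-induced protodesilylation of a silylalkyne, buffered by acetic acid so that the acetate and the propargylic senecioate survive; no stereocentre is involved.

Step 5
Reactants: 9 (2R)-2-hydroxypropanoic acid; 10 2,2-dimethylpropanal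
Product: 11 (2R,5R)-2-tert-butyl-5-methyl-1,3-dioxolan-4-one
Conditions: TsOH·H2O (cat.), H2SO4 (cat.), pentane, reflux, Dean–Stark; crystallisation from pentane/Et2O, −78 °C
Reagents that add atoms: none
Why: Acid-catalysed acetalisation with water removal (first stage of Seebach self-regeneration of stereocentres) gives the cis-dioxolanone as the thermodynamic, crystallisable product, leaving the lactate centre untouched and storing its chirality in the new acetal centre (2R).

Step 6
Reactants: 11 (2R,5R)-2-tert-butyl-5-methyl-1,3-dioxolan-4-one; 12 tert-butyl 2-bromoacetate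
Product: 13 tert-butyl 2-[(2R,4S)-2-tert-butyl-4-methyl-5-oxo-1,3-dioxolan-4-yl]acetate
Conditions: LiN(iPr)2 (1.05 equiv), THF, −78 °C; then 12, −78 to −30 °C
Reagents that add atoms: none
Why: Diastereoselective enolate alkylation in which the electrophile enters anti to the tert-butyl group on the acetal carbon (dr above 95:5), creating the quaternary centre that becomes C4 with the S configuration.

Step 7
Reactants: 13 tert-butyl 2-[(2R,4S)-2-tert-butyl-4-methyl-5-oxo-1,3-dioxolan-4-yl]acetate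
Product: 14 (2S)-4-tert-butoxy-2-hydroxy-2-methyl-4-oxobutanoic acid
Conditions: LiOH (2.2 equiv), THF/H2O, 0 °C; then 1 M HCl to pH 3
Reagents that add atoms: lithium hydroxide, [Li+].[OH-]
Why: Saponification of the activated acylal-type lactone releases pivalaldehyde and the α-hydroxy acid at 0 °C while the hindered tert-butyl ester survives; the quaternary centre is not involved.

Step 8
Reactants: 14 (2S)-4-tert-butoxy-2-hydroxy-2-methyl-4-oxobutanoic acid
Product: 16 tert-butyl (3S)-4-chloro-3-methyl-4-oxo-3-[(trimethylsilyl)oxy]butanoate, via bis-silyl derivative 15 (not isolated)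
Conditions: Me3SiCl (2.3 equiv), Et3N (2.4 equiv), 4-(dimethylamino)pyridine (cat.), CH2Cl2, 0 °C to rt; then (COCl)2 (1.1 equiv), DMF (cat.), 0 °C; used crude
Reagents that add atoms: chlorotrimethylsilane, C[Si](C)(C)Cl; oxalyl chloride, O=C(Cl)C(Cl)=O
Why: Silylation of both hydroxyl functions followed by Vilsmeier-type exchange of the silyl ester for the acid chloride gives the acyl donor without free HCl, keeping the tertiary oxygen masked and the tert-butyl ester intact; no bond to the stereocentre is broken.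

Step 9
Reactants: 8 (4S,6S)-1-acetoxy-6-methylocta-2,7-diyn-4-yl 3-methylbut-2-enoate; 16 tert-butyl (3S)-4-chloro-3-methyl-4-oxo-3-[(trimethylsilyl)oxy]butanoate
Product: 19 tert-butyl 2-[(2S)-5-[(2S,4S)-7-acetoxy-4-[(3-methylbut-2-enoyl)oxy]hept-5-yn-2-yl]-2-methyl-3-oxo-2,3-dihydrofuran-2-yl]acetate, via silyloxy ynone 17 (not isolated), via enaminone 18 (not isolated)
Conditions: PdCl2(PPh3)2 (2 mol%), CuI (4 mol%), Et3N (1.5 equiv), THF, rt; then Et2NH (1.5 equiv), rt; then AcOH, H2O, rt
Reagents that add atoms: none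
Why: Acyl Sonogashira coupling gives the ynone, diethylamine adds to it in a conjugate sense faster than the ynone can isomerise at C10, and aqueous acid removes the silyl group so that the tertiary hydroxyl closes onto the iminium carbon (5-exo-trig addition–elimination with loss of diethylamine) to form ring A, leaving C4, C8 and C10 untouched.

Step 10
Reactants: 19 tert-butyl 2-[(2S)-5-[(2S,4S)-7-acetoxy-4-[(3-methylbut-2-enoyl)oxy]hept-5-yn-2-yl]-2-methyl-3-oxo-2,3-dihydrofuran-2-yl]acetate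
Product: 20 2-[(2S)-5-[(2S,4S)-7-acetoxy-4-[(3-methylbut-2-enoyl)oxy]hept-5-yn-2-yl]-2-methyl-3-oxo-2,3-dihydrofuran-2-yl]acetic acid
Conditions: CF3CO2H/CH2Cl2 (1:4), 0 °C to rt
Reagents that add atoms: none
Why: Acidolysis of the tert-butyl ester (E1 loss of isobutene) leaves the furanone, the acetate and the senecioate intact; no stereocentre is involved.

Step 11
Reactants: 20 2-[(2S)-5-[(2S,4S)-7-acetoxy-4-[(3-methylbut-2-enoyl)oxy]hept-5-yn-2-yl]-2-methyl-3-oxo-2,3-dihydrofuran-2-yl]acetic acid; 21 carbon monoxide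
Product: 23 (4S,5E,8S,10S)-13-acetoxy-8-[(3-methylbut-2-enoyl)oxy]-3-oxo-1,4-epoxygermacra-1,5,7(11)-trien-12,6-olide (target CNP0102620.1), via acid chloride 22 (not isolated)
Conditions: Me2C=C(Cl)NMe2 (1.1 equiv), CH2Cl2, 0 °C to rt; then added over 12 h to Pd(PPh3)4 (10 mol%), 2,6-di-tert-butyl-4-methylpyridine (1.5 equiv), CO (20 bar), toluene, 90 °C, final 1 mM
Reagents that add atoms: none
Why: Proposed new method: the acid chloride adds oxidatively to zerovalent palladium, CO pressure holds the acylpalladium against decarbonylation, an intramolecular 10-exo-dig syn-acylpalladation of the alkyne forms C6–C7 and closes ring C, CO inserts into the resulting C11–Pd bond, and the enol oxygen of the new C6 ketone attacks that second acylpalladium to close ring B, so that syn addition places C6 and C12 cis on C7=C11 and the ring enforces the 5E geometry without forming or touching any stereocentre; the closest known reaction types are the intermolecular acylpalladation of internal alkynes under CO with lactone formation and the palladium-catalysed carbonylative lactonisation of (Z)-β-iodoenones by O-enolate trapping, the untested element being alkyne insertion in a medium-ring sense, which the rigid furanone, the quaternary C4 and high dilution should assist.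

**Compound list**

1 | (E)-but-2-enal (crotonaldehyde) | C/C=C/C=O | starting material
2 | ethynyltri(propan-2-yl)silane | C#C[Si](C(C)C)(C(C)C)C(C)C | starting material
3 | (3S)-3-methyl-5-[tri(propan-2-yl)silyl]pent-4-ynal | O=CC[C@H](C)C#C[Si](C(C)C)(C(C)C)C(C)C | intermediate
4 | prop-2-yn-1-yl acetate | CC(=O)OCC#C | starting material
5 | (4S,6S)-4-hydroxy-6-methyl-8-[tri(propan-2-yl)silyl]octa-2,7-diyn-1-yl acetate | CC(=O)OCC#C[C@@H](O)C[C@H](C)C#C[Si](C(C)C)(C(C)C)C(C)C | intermediate
6 | 3-methylbut-2-enoic acid (senecioic acid) | CC(C)=CC(=O)O | starting material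
7 | (4S,6S)-1-acetoxy-6-methyl-8-[tri(propan-2-yl)silyl]octa-2,7-diyn-4-yl 3-methylbut-2-enoate | CC(=O)OCC#C[C@@H](OC(=O)C=C(C)C)C[C@H](C)C#C[Si](C(C)C)(C(C)C)C(C)C | intermediate
8 | (4S,6S)-1-acetoxy-6-methylocta-2,7-diyn-4-yl 3-methylbut-2-enoate | CC(=O)OCC#C[C@@H](OC(=O)C=C(C)C)C[C@H](C)C#C | intermediate
9 | (2R)-2-hydroxypropanoic acid ((R)-lactic acid) | C[C@@H](O)C(=O)O | starting material
10 | 2,2-dimethylpropanal (pivalaldehyde) | CC(C)(C)C=O | starting material
11 | (2R,5R)-2-tert-butyl-5-methyl-1,3-dioxolan-4-one | C[C@H]1O[C@@H](C(C)(C)C)OC1=O | intermediate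
12 | tert-butyl 2-bromoacetate | CC(C)(C)OC(=O)CBr | starting material
13 | tert-butyl 2-[(2R,4S)-2-tert-butyl-4-methyl-5-oxo-1,3-dioxolan-4-yl]acetate | CC(C)(C)OC(=O)C[C@]1(C)O[C@@H](C(C)(C)C)OC1=O | intermediate
14 | (2S)-4-tert-butoxy-2-hydroxy-2-methyl-4-oxobutanoic acid | CC(C)(C)OC(=O)C[C@](C)(O)C(=O)O | intermediate
15 | trimethylsilyl (2S)-4-tert-butoxy-2-methyl-4-oxo-2-[(trimethylsilyl)oxy]butanoate | CC(C)(C)OC(=O)C[C@](C)(O[Si](C)(C)C)C(=O)O[Si](C)(C)C | intermediate (not isolated)
16 | tert-butyl (3S)-4-chloro-3-methyl-4-oxo-3-[(trimethylsilyl)oxy]butanoate | CC(C)(C)OC(=O)C[C@](C)(O[Si](C)(C)C)C(Cl)=O | intermediate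
17 | tert-butyl (3S,7S,9S)-12-acetoxy-3,7-dimethyl-9-[(3-methylbut-2-enoyl)oxy]-4-oxo-3-[(trimethylsilyl)oxy]dodeca-5,10-diynoate | CC(=O)OCC#C[C@@H](OC(=O)C=C(C)C)C[C@H](C)C#CC(=O)[C@@](C)(O[Si](C)(C)C)CC(=O)OC(C)(C)C | intermediate (not isolated)
18 | tert-butyl (3S,7S,9S)-12-acetoxy-6-(diethylamino)-3,7-dimethyl-9-[(3-methylbut-2-enoyl)oxy]-4-oxo-3-[(trimethylsilyl)oxy]dodec-5-en-10-ynoate (alkene geometry not defined) | CC(=O)OCC#C[C@@H](OC(=O)C=C(C)C)C[C@H](C)C(N(CC)CC)=CC(=O)[C@@](C)(O[Si](C)(C)C)CC(=O)OC(C)(C)C | intermediate (not isolated)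
19 | tert-butyl 2-[(2S)-5-[(2S,4S)-7-acetoxy-4-[(3-methylbut-2-enoyl)oxy]hept-5-yn-2-yl]-2-methyl-3-oxo-2,3-dihydrofuran-2-yl]acetate | CC(=O)OCC#C[C@@H](OC(=O)C=C(C)C)C[C@H](C)C1=CC(=O)[C@](C)(CC(=O)OC(C)(C)C)O1 | intermediate
20 | 2-[(2S)-5-[(2S,4S)-7-acetoxy-4-[(3-methylbut-2-enoyl)oxy]hept-5-yn-2-yl]-2-methyl-3-oxo-2,3-dihydrofuran-2-yl]acetic acid | CC(=O)OCC#C[C@@H](OC(=O)C=C(C)C)C[C@H](C)C1=CC(=O)[C@](C)(CC(=O)O)O1 | intermediate
21 | carbon monoxide | [C-]#[O+] | starting material
22 | 2-[(2S)-5-[(2S,4S)-7-acetoxy-4-[(3-methylbut-2-enoyl)oxy]hept-5-yn-2-yl]-2-methyl-3-oxo-2,3-dihydrofuran-2-yl]acetyl chloride | CC(=O)OCC#C[C@@H](OC(=O)C=C(C)C)C[C@H](C)C1=CC(=O)[C@](C)(CC(Cl)=O)O1 | intermediate (not isolated)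
23 | (4S,5E,8S,10S)-13-acetoxy-8-[(3-methylbut-2-enoyl)oxy]-3-oxo-1,4-epoxygermacra-1,5,7(11)-trien-12,6-olide | CC(=O)OCC1=C2/C(=C\[C@]3(C)OC(=CC3=O)[C@@H](C)C[C@@H]2OC(=O)C=C(C)C)OC1=O | target

**Step count and risks**

Total step count: 11. Longest linear sequence: 7 steps (1, 2, 3, 4, 9, 10, 11; the branch 5, 6, 7, 8, 9, 10, 11 is equally long).

The three steps most likely to fail:

Step 11 is the least secure. Alkyne insertion into an acylpalladium in a ten-membered-ring sense has no direct precedent. Insertion could also occur in the endo sense, the alkenylpalladium carries a β-acetoxy group that could eliminate to an allene before CO inserts, and zerovalent palladium can ionise propargylic esters. The fallback sets out from 19 and comes back at 23; it replaces insertion by transmetalation. Syn-diboration of the alkyne of 19 (Pt(PPh3)4 3 mol%, bis(pinacolato)diboron, DMF, 80 °C) gives the cis-bis-boronate tert-butyl 2-[(2S)-5-[(2S,4S,5Z)-7-acetoxy-4-[(3-methylbut-2-enoyl)oxy]-5,6-bis(4,4,5,5-tetramethyl-1,3,2-dioxaborolan-2-yl)hept-5-en-2-yl]-2-methyl-3-oxo-2,3-dihydrofuran-2-yl]acetate F5. CF3CO2H in CH2Cl2 then gives the corresponding acetic acid F6, and Me2C=C(Cl)NMe2 converts it into the acetyl chloride F7. F7 is added slowly to Pd(PPh3)4 and anhydrous K3PO4 in toluene at 60 °C, where an intramolecular acyl Suzuki–Miyaura coupling at the C7 boronate closes ring C. The product is the macrocyclic β-boryl enone (4S,8S,10S)-13-acetoxy-8-[(3-methylbut-2-enoyl)oxy]-11-(4,4,5,5-tetramethyl-1,3,2-dioxaborolan-2-yl)-12-nor-1,4-epoxygermacra-1,7(11)-diene-3,6-dione F8; its remaining boron is cis to the C6 ketone because the diboration is syn and the coupling retentive. Oxidative carbonylation of that boronate (Pd(OAc)2 10 mol%, p-benzoquinone, CO 1 bar, THF, 40 °C), with the acylpalladium trapped by the enol oxygen of the C6 ketone, closes ring B and gives 23.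

Step 2 is the next risk. Aldehyde 3 is unbranched at the α-carbon, so aldol side reactions and a lower enantiomeric excess are possible, and propargyl acetate is a less common alkyne donor. The fallback sets out from 3 and comes back at 5; it sets C8 by reagent-controlled reduction instead of by C–C bond formation. Addition of the zinc acetylide of 4 (Et2Zn, toluene, then 3, no chiral ligand) gives (4RS,6S)-4-hydroxy-6-methyl-8-[tri(propan-2-yl)silyl]octa-2,7-diyn-1-yl acetate F1. Dess–Martin periodinane oxidises it to the ynone (6S)-6-methyl-4-oxo-8-[tri(propan-2-yl)silyl]octa-2,7-diyn-1-yl acetate F2. Noyori asymmetric transfer hydrogenation (RuCl(p-cymene)[(S,S)-TsDPEN], iPrOH, rt) then gives 5.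

Step 9 is the third risk. The α-silyloxy acid chloride is hindered, the ynone could isomerise at C10 before the amine adds, and diethylamine could attack the esters. The fallback sets out from 16 and comes back at 19; it makes the ynone by aldehyde alkynylation and oxidation. LiAlH(OtBu)3 (THF, −78 °C) reduces 16 to the aldehyde tert-butyl (3S)-3-methyl-4-oxo-3-[(trimethylsilyl)oxy]butanoate F3. Zinc acetylide addition of 8 (Zn(OTf)2, Et3N, toluene, rt) gives the propargylic alcohol tert-butyl (3S,4RS,7S,9S)-12-acetoxy-4-hydroxy-3,7-dimethyl-9-[(3-methylbut-2-enoyl)oxy]-3-[(trimethylsilyl)oxy]dodeca-5,10-diynoate F4, whose new carbinol centre is removed in the next operation. Dess–Martin periodinane gives 17, here isolated, and Et2NH followed by AcOH/H2O gives 19 through 18.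

**Further compounds**

F1 | step 2 | (4RS,6S)-4-hydroxy-6-methyl-8-[tri(propan-2-yl)silyl]octa-2,7-diyn-1-yl acetate (both C4 epimers) | CC(=O)OCC#CC(O)C[C@H](C)C#C[Si](C(C)C)(C(C)C)C(C)C
F2 | step 2 | (6S)-6-methyl-4-oxo-8-[tri(propan-2-yl)silyl]octa-2,7-diyn-1-yl acetate | CC(=O)OCC#CC(=O)C[C@H](C)C#C[Si](C(C)C)(C(C)C)C(C)C
F3 | step 9 | tert-butyl (3S)-3-methyl-4-oxo-3-[(trimethylsilyl)oxy]butanoate | CC(C)(C)OC(=O)C[C@](C)(O[Si](C)(C)C)C=O
F4 | step 9 | tert-butyl (3S,4RS,7S,9S)-12-acetoxy-4-hydroxy-3,7-dimethyl-9-[(3-methylbut-2-enoyl)oxy]-3-[(trimethylsilyl)oxy]dodeca-5,10-diynoate (both C4 epimers) | CC(=O)OCC#C[C@@H](OC(=O)C=C(C)C)C[C@H](C)C#CC(O)[C@@](C)(O[Si](C)(C)C)CC(=O)OC(C)(C)C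
F5 | step 11 | tert-butyl 2-[(2S)-5-[(2S,4S,5Z)-7-acetoxy-4-[(3-methylbut-2-enoyl)oxy]-5,6-bis(4,4,5,5-tetramethyl-1,3,2-dioxaborolan-2-yl)hept-5-en-2-yl]-2-methyl-3-oxo-2,3-dihydrofuran-2-yl]acetate | CC(=O)OC/C(B1OC(C)(C)C(C)(C)O1)=C(/B1OC(C)(C)C(C)(C)O1)[C@@H](OC(=O)C=C(C)C)C[C@H](C)C1=CC(=O)[C@](C)(CC(=O)OC(C)(C)C)O1
F6 | step 11 | 2-[(2S)-5-[(2S,4S,5Z)-7-acetoxy-4-[(3-methylbut-2-enoyl)oxy]-5,6-bis(4,4,5,5-tetramethyl-1,3,2-dioxaborolan-2-yl)hept-5-en-2-yl]-2-methyl-3-oxo-2,3-dihydrofuran-2-yl]acetic acid | CC(=O)OC/C(B1OC(C)(C)C(C)(C)O1)=C(/B1OC(C)(C)C(C)(C)O1)[C@@H](OC(=O)C=C(C)C)C[C@H](C)C1=CC(=O)[C@](C)(CC(=O)O)O1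
F7 | step 11 | 2-[(2S)-5-[(2S,4S,5Z)-7-acetoxy-4-[(3-methylbut-2-enoyl)oxy]-5,6-bis(4,4,5,5-tetramethyl-1,3,2-dioxaborolan-2-yl)hept-5-en-2-yl]-2-methyl-3-oxo-2,3-dihydrofuran-2-yl]acetyl chloride | CC(=O)OC/C(B1OC(C)(C)C(C)(C)O1)=C(/B1OC(C)(C)C(C)(C)O1)[C@@H](OC(=O)C=C(C)C)C[C@H](C)C1=CC(=O)[C@](C)(CC(Cl)=O)O1
F8 | step 11 | (4S,8S,10S)-13-acetoxy-8-[(3-methylbut-2-enoyl)oxy]-11-(4,4,5,5-tetramethyl-1,3,2-dioxaborolan-2-yl)-12-nor-1,4-epoxygermacra-1,7(11)-diene-3,6-dione (boron cis to the C6 ketone) | CC(=O)OC/C(B1OC(C)(C)C(C)(C)O1)=C2/C(=O)C[C@]3(C)OC(=CC3=O)[C@@H](C)C[C@@H]2OC(=O)C=C(C)C
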